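**Strategy.** Counting from the ester carbon (C1), the methyl centres C4 and C8 are mirror images across C6, so C3–C9 is a hidden meso carbocycle: cis-3,6-dimethylcyclohept-4-enone with C6 as carbonyl carbon and C3=C9 as ring alkene. One [4+3] cycloaddition of the oxyallyl cation from tetrabromoacetone with symmetrical (2E,4E)-hexa-2,4-diene, the only precursor needed, forms C4–C5 and C7–C8, closes this ring and sets the cis methyl pair. The ring then directs the C6 peroxide, ozonolysis opens it in two directions, a lipase tells the enantiotopic arms apart, and the 1,2-dioxane is closed last as a peroxy-hemiketal.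

Key step: step 1

Remark: carbon numbers C1–C16 are those of the target chain (C1 = ester carbon; the dioxane holds C3–C6); MOP = 2-methoxypropan-2-yl.
Assumption: Pseudomonas lipases are taken to act on the CH2O arm attached to the (S)-configured methyl-bearing carbon, as with meso-2,4-dimethylpentane-1,5-diol derivatives; in 10 and 11 that is the C9 arm.

**Step 1**
Reactants: 1 (2E,4E)-hexa-2,4-diene; 2 1,1,3,3-tetrabromoacetone
Product: 4 cis-3,6-dimethylcyclohept-4-en-1-one (meso ketone), via dibromo cycloadduct 3 (not isolated)
Conditions: Fe2(CO)9, excess 1, C6H6, 60 °C; then Zn–Cu couple, NH4Cl, MeOH, rt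
Reagents that add atoms: none
Why: Zerovalent iron from Fe2(CO)9 removes two bromides from 2 to give an iron-bound dibromo-oxyallyl cation, a three-carbon 2π partner that bonds to both termini of the s-cis diene 1, and zinc–copper couple then reduces the two remaining C–Br bonds of 3. The closest known reaction type is the iron-carbonyl-promoted [4+3] cycloaddition of polybromoketones with open-chain 1,3-dienes followed by reductive debromination. The seven-membered carbocycle (C3–C9, C6 as carbonyl carbon) is closed by intermolecular [4+3] cycloaddition that forms C4–C5 and C7–C8 in the same operation. The two new stereocentres C4 and C8 are controlled by the (E,E) geometry of 1: suprafacial bonding at both diene termini turns the two outward methyl groups into a cis pair, so 4 is the meso isomer. The step needs retention of diene geometry (there is no regiochemical question because both partners are symmetrical), and this is secured because only the (E,E) isomer reaches the s-cis conformation easily and ring closure of any zwitterionic intermediate should outrun bond rotation; the bromine-bearing centres of 3 do not matter because they end as CH2.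

**Step 2**
Reactants: 4 cis-3,6-dimethylcyclohept-4-en-1-one
Product: 5 cis-3,7-dimethyl-5-methylidenecyclohept-1-ene (meso)
Conditions: Ph3PCH3Br, KOtBu, THF, 0 °C → rt
Reagents that add atoms: methyltriphenylphosphonium bromide, C[P+](c1ccccc1)(c1ccccc1)c1ccccc1.[Br-]
Why: Wittig methylenation of an unhindered ketone whose stereocentres are β to the carbonyl and cannot epimerise, so the meso cis relationship is kept.

**Step 3**
Reactants: 5 cis-3,7-dimethyl-5-methylidenecyclohept-1-ene
Product: 7 1-hydroperoxy-1,3,6-trimethylcyclohept-4-ene (OOH trans to both ring methyls; meso), via triethylsilyl peroxide 6 (not isolated)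
Conditions: Co(acac)2 (cat.), Et3SiH, O2 (1 atm), ClCH2CH2Cl, rt; SiO2 plug; then HCl (cat.), MeOH, 0 °C
Reagents that add atoms: dioxygen, O=O
Why: Mukaiyama–Isayama silylperoxidation, in which the cobalt hydride delivers H to the exocyclic CH2 (a 1,1-disubstituted alkene reacts faster than the ring 1,2-disubstituted one) and the tertiary C6 radical is expected to take up O2 along the axial trajectory, on the face away from the two equatorial ring methyls, so that the new C6 methyl is equatorial; acid methanolysis removes the silyl group and the minor C6 epimer (also meso) is removed by chromatography.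

**Step 4**
Reactants: 7 1-hydroperoxy-1,3,6-trimethylcyclohept-4-ene
Product: 8 1-[(2-methoxypropan-2-yl)peroxy]-1,3,6-trimethylcyclohept-4-ene (meso peroxyketal)
Conditions: 2-methoxypropene, PPTS (cat.), CH2Cl2, 0 °C
Reagents that add atoms: 2-methoxypropene, COC(C)=C
Why: Acid-catalysed addition of the hydroperoxide O–H to the enol ether gives a peroxyketal, a hydroperoxide protecting group that tolerates hydride, carbonate, ylides and mild oxidants, without touching C6.

**Step 5**
Reactants: 8 ring peroxyketal
Product: 10 (2R,4s,6S)-4-[(2-methoxypropan-2-yl)peroxy]-2,4,6-trimethylheptane-1,7-diol (meso diol), via ozonide 9 (not isolated)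
Conditions: O3, CH2Cl2, −78 °C; then NaBH4, EtOH, −78 °C → rt
Reagents that add atoms: ozone, [O-][O+]=O
Why: Ozonolysis of the only alkene (C3=C9) and borohydride reduction of the ozonide open the ring in both directions to a meso diol, while the dialkyl-type peroxyketal is not reduced by NaBH4 and C4, C6 and C8 are untouched.

**Step 6**
Reactants: 10 meso diol
Product: 11 meso diacetate of 10
Conditions: Ac2O, pyridine, DMAP (cat.), CH2Cl2, 0 °C → rt
Reagents that add atoms: acetic anhydride, CC(=O)OC(C)=O
Why: DMAP-catalysed acetylation of two unhindered primary alcohols prepares the substrate for enzymatic hydrolysis.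

**Step 7**
Reactants: 11 meso diacetate
Product: 12 (2R,4S,6S)-7-hydroxy-4-[(2-methoxypropan-2-yl)peroxy]-2,4,6-trimethylheptyl acetate (free OH on C9, acetate on C3)
Conditions: Pseudomonas fluorescens lipase (Amano AK), pH 7 phosphate buffer/acetone, rt, stopped when 11 is consumed
Reagents that add atoms: none
Why: Lipase-catalysed enantiotopic-group-selective hydrolysis of a meso diacetate should cleave the acetate on the C9 arm (the arm on the S-configured centre), which fixes the absolute configuration of C4, C6 and C8 in one event; the minor enantiomer still carries its acetate on the fast-reacting arm and is hydrolysed on to diol 10 (recycled through step 6), which raises the ee of 12.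

**Step 8**
Reactants: 12 monoacetate
Product: 13 4-[(2-methoxypropan-2-yl)peroxy]-2,4,6-trimethyl-7-oxoheptyl acetate (C9 aldehyde)
Conditions: Dess–Martin periodinane, pyridine, CH2Cl2, 0 °C → rt
Reagents that add atoms: none
Why: Dess–Martin oxidation of a primary alcohol under buffered, non-basic conditions should not epimerise the α-centre C8, and the aldehyde is used at once.

**Step 9**
Reactants: 14 (7-bromoheptyl)benzene
Product: 15 triphenyl(7-phenylheptyl)phosphonium bromide
Conditions: PPh3, MeCN, reflux
Reagents that add atoms: triphenylphosphine, c1ccccc1P(c1ccccc1)c1ccccc1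
Why: SN2 quaternisation of triphenylphosphine by a primary alkyl bromide.

**Step 10**
Reactants: 13 C9 aldehyde; 15 triphenyl(7-phenylheptyl)phosphonium bromide
Product: 17 (Z)-4-[(2-methoxypropan-2-yl)peroxy]-2,4,6-trimethyl-14-phenyltetradec-7-enyl acetate, via phosphorus ylide 16 (not isolated)
Conditions: 15, NaN(SiMe3)2, THF, 0 °C; then 13, −78 °C → rt
Reagents that add atoms: none
Why: Wittig olefination with a non-stabilised ylide forms C9=C10 (Z expected, geometry irrelevant), and peroxyketals and acetates tolerate ylides at low temperature while the fast addition keeps C8 intact.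

**Step 11**
Reactants: 17 Z-alkene
Product: 18 4-[(2-methoxypropan-2-yl)peroxy]-2,4,6-trimethyl-14-phenyltetradecyl acetate
Conditions: 2-nitrobenzenesulfonohydrazide (NBSH), Et3N, CH2Cl2, rt
Reagents that add atoms: none
Why: Diimide reduction adds H2 to the disubstituted alkene by concerted syn transfer and, unlike catalytic hydrogenation, leaves the O–O bond intact.

**Step 12**
Reactants: 18 saturated acetate
Product: 19 4-[(2-methoxypropan-2-yl)peroxy]-2,4,6-trimethyl-14-phenyltetradecan-1-ol
Conditions: K2CO3 (cat.), MeOH, rt
Reagents that add atoms: none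
Why: Carbonate-catalysed transesterification frees the C3 alcohol, and the peroxyketal is stable to base.

**Step 13**
Reactants: 19 C3 alcohol
Product: 20 4-[(2-methoxypropan-2-yl)peroxy]-2,4,6-trimethyl-14-phenyltetradecanoic acid
Conditions: TEMPO (cat.), NaOCl (cat.), NaClO2, MeCN/phosphate buffer (pH 6.7), 35 °C
Reagents that add atoms: sodium chlorite, [Na+].[O-]Cl=O
Why: TEMPO/chlorite oxidation takes the primary alcohol through the aldehyde to the acid at near-neutral pH, which should leave the α-centre C4 and the acid-sensitive peroxyketal intact.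

**Step 14**
Reactants: 20 carboxylic acid
Product: 22 methyl (4R,6S,8R)-6-[(2-methoxypropan-2-yl)peroxy]-4,6,8-trimethyl-3-oxo-16-phenylhexadecanoate, via acyl imidazolide 21 (not isolated)
Conditions: CDI, THF, rt; then Mg(O2CCH2CO2Me)2, rt → 40 °C; aq. NH4Cl work-up
Reagents that add atoms: magnesium bis(methyl malonate), COC(=O)CC(=O)[O-].COC(=O)CC(=O)[O-].[Mg+2]
Why: Masamune–Brooks homologation, in which the acyl imidazolide is C-acylated by the magnesium malonate enolate and decarboxylation delivers the β-keto ester (C1–C3) under neutral conditions, with no Lewis acid or reducing metal near the peroxide.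

**Step 15**
Reactants: 22 protected β-keto ester
Product: 24 methyl 2-[(3S,4R,6S)-3-hydroxy-4,6-dimethyl-6-[(2R)-2-methyl-10-phenyldecyl]-1,2-dioxan-3-yl]acetate (target), via hydroperoxy keto ester 23 (not isolated)
Conditions: AcOH/THF/H2O (4:2:1), rt
Reagents that add atoms: none
Why: Mild acid hydrolysis of the peroxyketal frees the C6 hydroperoxide, which adds to the C3 ketone to close the six-membered peroxy-hemiketal; C3 is set under thermodynamic control (reversible hemiketalisation) with OH axial (anomeric effect, hydrogen bond to the ester) and CH2CO2Me, the C4 methyl and the C6 chain equatorial, as in the target.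

**Compound list**
1 | (2E,4E)-hexa-2,4-diene | C/C=C/C=C/C | starting material
2 | 1,1,3,3-tetrabromoacetone | O=C(C(Br)Br)C(Br)Br | starting material
3 | 2,7-dibromo-cis-3,6-dimethylcyclohept-4-en-1-one (bromine centres as a mixture) | O=C1C(Br)[C@H](C)C=C[C@H](C)C1Br | intermediate
4 | cis-3,6-dimethylcyclohept-4-en-1-one (meso, 3R,6S) | O=C1C[C@H](C)C=C[C@H](C)C1 | intermediate
5 | cis-3,7-dimethyl-5-methylidenecyclohept-1-ene (meso) | C=C1C[C@H](C)C=C[C@H](C)C1 | intermediate
6 | triethyl[(1,3,6-trimethylcyclohept-4-en-1-yl)peroxy]silane, ring methyls cis, peroxy group trans to both (meso) | C1=C[C@H](C)C[C@@](C)(OO[Si](CC)(CC)CC)C[C@@H]1C | intermediate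
7 | 1-hydroperoxy-1,3,6-trimethylcyclohept-4-ene, ring methyls cis, OOH trans to both (meso) | C1=C[C@H](C)C[C@@](C)(OO)C[C@@H]1C | intermediate
8 | 1-[(2-methoxypropan-2-yl)peroxy]-1,3,6-trimethylcyclohept-4-ene, same relative configuration (meso) | C1=C[C@H](C)C[C@@](C)(OOC(C)(C)OC)C[C@@H]1C | intermediate
9 | 4-[(2-methoxypropan-2-yl)peroxy]-2,4,6-trimethyl-8,9,10-trioxabicyclo[5.2.1]decane (ozonide, bridgehead carbons not defined) | O1C2OOC1[C@@H](C)C[C@](C)(OOC(C)(C)OC)C[C@H]2C | intermediate
10 | (2R,4s,6S)-4-[(2-methoxypropan-2-yl)peroxy]-2,4,6-trimethylheptane-1,7-diol (meso) | OC[C@H](C)C[C@@](C)(OOC(C)(C)OC)C[C@H](C)CO | intermediate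
11 | (2R,4s,6S)-4-[(2-methoxypropan-2-yl)peroxy]-2,4,6-trimethylheptane-1,7-diyl diacetate (meso) | CC(=O)OC[C@H](C)C[C@@](C)(OOC(C)(C)OC)C[C@H](C)COC(C)=O | intermediate
12 | (2R,4S,6S)-7-hydroxy-4-[(2-methoxypropan-2-yl)peroxy]-2,4,6-trimethylheptyl acetate | CC(=O)OC[C@H](C)C[C@@](C)(OOC(C)(C)OC)C[C@H](C)CO | intermediate
13 | 4-[(2-methoxypropan-2-yl)peroxy]-2,4,6-trimethyl-7-oxoheptyl acetate (stereocentres arranged as in 12) | CC(=O)OC[C@H](C)C[C@@](C)(OOC(C)(C)OC)C[C@H](C)C=O | intermediate
14 | (7-bromoheptyl)benzene | BrCCCCCCCc1ccccc1 | starting material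
15 | triphenyl(7-phenylheptyl)phosphonium bromide | [Br-].c1ccccc1CCCCCCC[P+](c1ccccc1)(c1ccccc1)c1ccccc1 | intermediate
16 | triphenyl(7-phenylheptylidene)phosphorane | c1ccccc1CCCCCCC=P(c1ccccc1)(c1ccccc1)c1ccccc1 | intermediate
17 | (Z)-4-[(2-methoxypropan-2-yl)peroxy]-2,4,6-trimethyl-14-phenyltetradec-7-enyl acetate (stereocentres arranged as in 12) | CC(=O)OC[C@H](C)C[C@@](C)(OOC(C)(C)OC)C[C@H](C)/C=C\CCCCCCc1ccccc1 | intermediate
18 | 4-[(2-methoxypropan-2-yl)peroxy]-2,4,6-trimethyl-14-phenyltetradecyl acetate (stereocentres arranged as in 12) | CC(=O)OC[C@H](C)C[C@@](C)(OOC(C)(C)OC)C[C@H](C)CCCCCCCCc1ccccc1 | intermediate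
19 | 4-[(2-methoxypropan-2-yl)peroxy]-2,4,6-trimethyl-14-phenyltetradecan-1-ol (stereocentres arranged as in 12) | OC[C@H](C)C[C@@](C)(OOC(C)(C)OC)C[C@H](C)CCCCCCCCc1ccccc1 | intermediate
20 | 4-[(2-methoxypropan-2-yl)peroxy]-2,4,6-trimethyl-14-phenyltetradecanoic acid (stereocentres arranged as in 12) | OC(=O)[C@H](C)C[C@@](C)(OOC(C)(C)OC)C[C@H](C)CCCCCCCCc1ccccc1 | intermediate
21 | 1-(imidazol-1-yl)-4-[(2-methoxypropan-2-yl)peroxy]-2,4,6-trimethyl-14-phenyltetradecan-1-one (stereocentres arranged as in 12) | O=C(n1ccnc1)[C@H](C)C[C@@](C)(OOC(C)(C)OC)C[C@H](C)CCCCCCCCc1ccccc1 | intermediate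
22 | methyl (4R,6S,8R)-6-[(2-methoxypropan-2-yl)peroxy]-4,6,8-trimethyl-3-oxo-16-phenylhexadecanoate | COC(=O)CC(=O)[C@H](C)C[C@@](C)(OOC(C)(C)OC)C[C@H](C)CCCCCCCCc1ccccc1 | intermediate
23 | methyl (4R,6S,8R)-6-hydroperoxy-4,6,8-trimethyl-3-oxo-16-phenylhexadecanoate | COC(=O)CC(=O)[C@H](C)C[C@@](C)(OO)C[C@H](C)CCCCCCCCc1ccccc1 | intermediate
24 | methyl 2-[(3S,4R,6S)-3-hydroxy-4,6-dimethyl-6-[(2R)-2-methyl-10-phenyldecyl]-1,2-dioxan-3-yl]acetate | COC(=O)C[C@]1(O)OO[C@@](C)(C[C@H](C)CCCCCCCCc2ccccc2)C[C@H]1C | target

**Step count and risks**
Total steps: 15. Longest linear sequence: 14 (steps 1–8 and 10–15, from 1 and 2); step 9 is a one-step branch.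

Step 1 (key step). What may go wrong: the oxyallyl cation is generated faster than the mostly s-trans open-chain diene traps it and is lost to reduction and oligomerisation, or a stepwise addition allows bond rotation and erodes the cis relationship. The fallback sets out from 1, which is first complexed (Fe2(CO)9, Et2O, reflux) to tricarbonyl[η4-(2E,4E)-hexa-2,4-diene]iron F1, in which the diene is held s-cis on the metal. F1 then serves both as the four-carbon partner and as the zerovalent iron reductant toward 2 (C6H6, 80 °C), giving dibromide 3, and the same Zn–Cu reduction comes back to the route at 4.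

Step 3. What may go wrong: the C6 radical captures oxygen on both ring faces with little preference, or the peroxyl radical cyclises onto the ring alkene. The fallback is ionic and sets out from ketone 4: MeMgBr (THF, 0 °C) gives 1,3,6-trimethylcyclohept-4-en-1-ol F2 (either C1 epimer serves), and acid-catalysed perhydrolysis (50% H2O2, cat. H2SO4, 0 °C) exchanges OH for OOH through the tertiary cation. Because this capture is reversible, the mixture should drift toward the isomer with the C6 methyl equatorial and the hydroperoxy group axial, which is 7, where the route is rejoined.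

Step 7. What may go wrong: weak or reversed discrimination between the two enantiotopic acetoxymethyl arms, since the methyl centres sit one carbon from the reacting ester and next to a bulky quaternary carbon. The fallback sets out from diol 10 (step 6 is omitted) and moves the differentiation to acyl transfer (lipase, vinyl acetate, iPr2O, rt). Hydrolysis and acylation turn the same arm preference into opposite monoacetates, so an enzyme that attacks the C3 arm delivers 12 directly, with over-acylation to 11 removing the minor enantiomer. The route is rejoined at 12 and no new compound is made (F0).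

**Further compounds**
F1 | step 1 | tricarbonyl[η4-(2E,4E)-hexa-2,4-diene]iron (written as separate components) | C/C=C/C=C/C.[Fe].[C-]#[O+].[C-]#[O+].[C-]#[O+]
F2 | step 3 | 1,3,6-trimethylcyclohept-4-en-1-ol (ring methyls cis, C1 epimers) | C1=C[C@H](C)CC(C)(O)C[C@@H]1C
F0 | step 7 | none | none
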